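## The problem

Tricetin 3'-sulfate (16) is a flavone: a benzene ring A fused to a 4-pyranone ring C, with ring B attached by a single bond at C2. There is no stereocentre, so every difficulty is one of regiochemistry and functional-group tolerance. Five phenolic oxygens are present (O5, O7, O3', O4', O5') and only O3' carries the sulfate. Because O3' and O5' are interchanged by rotation about the C2–C1' bond, the task is to set one outer oxygen of the pyrogallol ring B apart from the adjacent pair, which a cyclic ketal across two neighbouring oxygens does. The aryl sulfate monoester is the fragile group: acid and the Lewis acids used to cleave aryl ethers destroy it, so it must be installed late, on a compound with a single free hydroxyl, and everything after it must be neutral. The free pyrogallol and phloroglucinol units are also oxidation-prone under base, so they should be unmasked only in the last step. The feature that invites a convergent construction is ring C: its carbonyl carbon C4 lies between the ring A carbon C4a and the two-carbon unit C3–C2 that carries ring B, while O1 sits on C8a, ortho to C4a. An ortho-iodophenol (iodine on C4a, hydroxyl on C8a), carbon monoxide (C4) and a ring B arylacetylene (C3, C2) therefore map exactly onto ring C.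

## Retrosynthesis

**16 from 15.** The last cut removes two O–CH2Ph bonds and the two C–O bonds of a diphenylmethylene ketal, all by hydrogenolysis at neutral pH. Methyl ethers would need boron halides, which the sulfate cannot survive, and esters would not survive the amine of the key step. The forward reaction must cleave four benzylic C–O bonds without saturating C2–C3 and without letting the medium turn acidic.

**15 from 14, and 14 from 13.** Cutting the S–O bond leads to 14, in which O3' is the only free hydroxyl, so sulfation needs no selectivity; sulfating free tricetin would give mixtures over five hydroxyls. Phenol 14 comes from silyl ether 13. A triisopropylsilyl ether is chosen for O3' because it is orthogonal to the hydrogenolysable groups, leaves with fluoride, and is inert to zerovalent palladium in an amine, where an allyl ether would be cleaved through a π-allyl complex.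

**13 from 2, 9 and 10.** Three bonds of ring C are cut together: C4a–C4, C4–C3 and O1–C2. This returns iodophenol 2, carbon monoxide 10 and arylacetylene 9. Cutting only one bond (O1–C8a, or the aroyl C–C bond of a diketone) would require a preformed carbonyl on one fragment and a separate ring closure. Here the precursors carry neither the carbonyl nor a ring C atom other than O1, and ring A and ring B are made independently. The forward step must favour CO insertion over direct alkynylation and six- over five-membered closure.

**2 from 1.** The C–I bond is cut to give commercial 3,5-bis(benzyloxy)phenol (1). The iodination must go ortho to the hydroxyl (C2) rather than to C4 between the two benzyloxy groups.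

**9 from 8.** The alkyne is cut to aldehyde 8 by a one-carbon homologation. The alternative, a Sonogashira coupling on a 5-halopyrogallol derivative, would start from a less accessible halide than a gallate.

**8 from 3 and 4.** Aldehyde 8 is traced through alcohol 7 and ester 6 to monoketal 5, and 5 to methyl gallate (3) and dichlorodiphenylmethane (4). The symmetry of 3 makes both vicinal diol pairs equivalent, so one ketal forms and leaves exactly one hydroxyl, the future O3'.

## Roads not taken

**Alternative 1: aryne insertion into an arylpropiolic acid.**
- Cut: C8a–O1 and C4a–C4. Ring A arrives as an aryne; the phenol oxygen and C4 both come from a ring B arylpropiolic acid.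
- Forward step: CsF releases the aryne from silyl triflate A2. The carboxylate of propiolic acid A3 adds to the aryne carbon remote from the neighbouring benzyloxy group, the aryl anion attacks the carbonyl, and the four-membered intermediate opens to the ortho-hydroxyaryl ynone A1.
- Merits: metal-free, no CO, and the flanking benzyloxy group orients the addition correctly by its inductive effect.
- Weak points:
  - No ring is closed; ring C must still be made from A1 in a further operation that faces the same six-versus-five question.
  - Insertion competes with simple O-arylation to the aryl ester and with protonation of the aryl anion.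
  - Arylpropiolic acids tend to decarboxylate when heated with fluoride.
  - Fluoride rules out a silyl ether at O3', so an allyl ether is needed, to be removed later with a palladium catalyst.
  - A2 would itself be made from iodophenol 2 (silylation, halogen–lithium exchange with retro-Brook migration, triflation), so the ring A regiochemistry question is not avoided and three steps are added. A3 lies one carboxylation beyond an alkyne of type 9.
- Comparison: this road is better in needing no pressure equipment and no palladium in the bond-forming step. The chosen plan sets against it three bonds and the ring in one operation from 2, and a route about four steps shorter.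

**Alternative 2: pyranone-masked polyketide folding of ring A.**
- Cut: C4a–C5, inside ring A, which is built last from a polyketide-like chain hung on a preformed 2-aryl-4-pyranone.
- Forward step: Mg(OMe)2 chelates the β-keto ester of A5. Pyranone carbon C5 (the future C4a), the α-carbon of a vinylogous ester, attacks the ester carbonyl; loss of methoxide and tautomerisation give the aromatic 5,7-dihydroxy ring of A4.
- Merits: biomimetic; the 5,7-oxygenation pattern is fixed by the chain, so no halogenation regiochemistry arises; no transition metal, no CO, no protecting groups on ring A.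
- Weak points:
  - A5 needs a long linear assembly (pyranone construction and chain extension).
  - The pyranone α-carbon is a weak nucleophile, and methoxide can open the pyranone or fold the chain by aldol pathways.
  - A4 has free O5 and O7, so after removal of the allyl group three phenols would compete in sulfation. Ring A would have to be reprotected, which adds steps.
- Comparison: this road is better in regiochemical certainty for ring A and in avoiding CO under pressure. The chosen plan is convergent and shorter, and delivers 13 already protected in the pattern that sulfation requires.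

**Alternative 3: copper-mediated O-arylation at C8a–O1.**
- Cut: O1–C8a only.
- Forward step: the enolate oxygen of bromoaryl diketone A7 couples with the C8a–Br carbon under CuI, 1,10-phenanthroline and K2CO3 to give flavone A6.
- Merits:
  - The tether fixes the ring size, so an aurone cannot form.
  - Ullmann-type enolate O-arylation is dependable and needs no CO pressure.
  - Ring B is needed only as ester A9, so the reduction, oxidation and homologation of steps 4–6 fall away.
- Weak points:
  - The ring A ketone A8 carries bromine meta to both oxygens, so it cannot be made by halogenating a phloroglucinol derivative. It needs a 5-bromoresorcinol sequence with an acylation that has its own ortho/para question.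
  - The crossed Claisen condensation of the hindered, doubly ortho-substituted ketone A8 with A9 is the weak link.
  - The allyl ether of A6 must later be removed with zerovalent palladium.
- Comparison: in step count this road is equal or slightly shorter on the ring B side, and its ring closure is probably the more robust. The chosen plan sets against it a ring A partner one step from commercial 1, union of the fragments and ring closure in a single operation without a strong-base condensation, and a fluoride-labile group at O3'.

Key step: step 7

## Remarks on the chemistry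

- 3,5-Bis(benzyloxy)phenol (1) is taken as a catalogue compound.
- Sulfates 15 and 16 would be handled as their sodium salts. They are drawn as the neutral hydrogen sulfates, which is the form of the target structure.
- No step creates a stereocentre. The E geometry written for the transient enaminone 12 is labile and has no bearing on the outcome.

## Route

Step 1
Reactants: 1 3,5-bis(benzyloxy)phenol
Product: 2 3,5-bis(benzyloxy)-2-iodophenol
Conditions: NIS (1.0 equiv), CH2Cl2, −20 → 0 °C
Reagents that add atoms: N-iodosuccinimide, O=C1CCC(=O)N1I
Why: Electrophilic aromatic iodination of a phloroglucinol-type ring is fast under mild conditions; C2 (between OH and OBn) is less crowded than C4 (between two OBn), is statistically doubled, and the hydrogen-bonded phenol steers the reagent ortho, so monoiodination at C2 should dominate with one equivalent in the cold.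

Step 2
Reactants: 3 methyl gallate; 4 dichlorodiphenylmethane
Product: 5 methyl 7-hydroxy-2,2-diphenyl-1,3-benzodioxole-5-carboxylate
Conditions: neat, 180 °C, N2 stream
Reagents that add atoms: none
Why: Thermal ketalisation of a catechol pair by double substitution at the gem-dichloride, driven by loss of HCl; only vicinal hydroxyls can close the five-membered dioxole and the two possible pairs are equivalent by symmetry, so a single monoketal with one free hydroxyl is expected.

Step 3
Reactants: 5 methyl 7-hydroxy-2,2-diphenyl-1,3-benzodioxole-5-carboxylate
Product: 6 methyl 2,2-diphenyl-7-(triisopropylsilyloxy)-1,3-benzodioxole-5-carboxylate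
Conditions: TIPSCl, imidazole, DMF, 23 °C
Reagents that add atoms: chlorotriisopropylsilane, CC(C)[Si](Cl)(C(C)C)C(C)C
Why: Imidazole-promoted O-silylation of the single phenol; the bulky triisopropylsilyl group gives an aryl silyl ether robust enough for hydride, strong base and hot amine yet removable by fluoride.

Step 4
Reactants: 6 methyl 2,2-diphenyl-7-(triisopropylsilyloxy)-1,3-benzodioxole-5-carboxylate
Product: 7 [2,2-diphenyl-7-(triisopropylsilyloxy)-1,3-benzodioxol-5-yl]methanol
Conditions: iBu2AlH (2.5 equiv), CH2Cl2, −78 → 0 °C; aq. potassium sodium tartrate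
Reagents that add atoms: none
Why: Hydride reduction of the aryl ester to the benzylic alcohol; iBu2AlH at low temperature leaves the ketal and the aryl silyl ether untouched.

Step 5
Reactants: 7 [2,2-diphenyl-7-(triisopropylsilyloxy)-1,3-benzodioxol-5-yl]methanol
Product: 8 2,2-diphenyl-7-(triisopropylsilyloxy)-1,3-benzodioxole-5-carbaldehyde
Conditions: MnO2 (excess), CH2Cl2, 23 °C
Reagents that add atoms: none
Why: Heterogeneous MnO2 oxidation is selective for benzylic alcohols, stops at the aldehyde and is neutral, so neither the ketal nor the silyl ether is at risk.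

Step 6
Reactants: 8 2,2-diphenyl-7-(triisopropylsilyloxy)-1,3-benzodioxole-5-carbaldehyde
Product: 9 6-ethynyl-2,2-diphenyl-4-(triisopropylsilyloxy)-1,3-benzodioxole
Conditions: Me3SiCHN2, LiN(iPr)2, THF, −78 → 23 °C
Reagents that add atoms: trimethylsilyldiazomethane, C[Si](C)(C)C=[N+]=[N-]
Why: Colvin rearrangement: the lithiated silyldiazomethane adds to the non-enolisable aldehyde, Peterson elimination and loss of N2 give an alkylidene carbene, and a 1,2-shift delivers the terminal arylacetylene in one step under conditions that avoid the carbonate–methanol medium that could loosen an aryl silyl ether.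

Step 7
Reactants: 2 3,5-bis(benzyloxy)-2-iodophenol; 9 6-ethynyl-2,2-diphenyl-4-(triisopropylsilyloxy)-1,3-benzodioxole; 10 carbon monoxide
Product: 13 5,7-bis(benzyloxy)-2-[2,2-diphenyl-7-(triisopropylsilyloxy)-1,3-benzodioxol-5-yl]chromen-4-one, via ortho-hydroxyaryl ynone 11 (not isolated), via diethylamino enaminone 12 (not isolated)
Conditions: PdCl2(PPh3)2 (5 mol %), CO (20 bar), Et2NH, 120 °C
Reagents that add atoms: none
Why: Diethylamine reduces the divalent palladium precatalyst to zerovalent palladium, which adds oxidatively to the C4a–I bond of 2; carbon monoxide then inserts to give an aroylpalladium iodide. The amine deprotonates the palladium-bound alkyne 9, and reductive elimination forms the C4–C3 bond and releases ynone 11. Diethylamine adds in conjugate fashion to 11 to give enaminone 12, and the C8a hydroxyl then attacks C2 and expels the amine, forming O1–C2. The closest known reaction type is the carbonylative Sonogashira coupling of ortho-iodophenols with terminal arylacetylenes that cyclises in situ to flavones in a secondary amine. Ring C closes by a 6-endo-trig addition–elimination at the β-carbon of the enaminone, and no stereocentre is formed. Two selectivities are needed: carbonylative rather than direct alkynylation (which would lead on to a 2-arylbenzofuran), and six- rather than five-membered closure (flavone, not aurone). The first is secured by the CO pressure together with the electron-rich, doubly ortho-substituted aryl–palladium bond, which inserts CO readily and relieves strain in doing so; the second by the amine, because in 12 only C2 is electrophilic, whereas the free ynone could also close 5-exo-dig. Benzyl ethers, the ketal and the hindered aryl silyl ether offer no bond that zerovalent palladium or a hot secondary amine should break, which is why a silyl and not an allyl ether protects O3'.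

Step 8
Reactants: 13 5,7-bis(benzyloxy)-2-[2,2-diphenyl-7-(triisopropylsilyloxy)-1,3-benzodioxol-5-yl]chromen-4-one
Product: 14 5,7-bis(benzyloxy)-2-(7-hydroxy-2,2-diphenyl-1,3-benzodioxol-5-yl)chromen-4-one
Conditions: Bu4NF, AcOH, THF, 0 °C
Reagents that add atoms: none
Why: Fluoride-induced desilylation of an aryl silyl ether, driven by the Si–F bond; the acetic acid buffer keeps the liberated phenoxide protonated, and benzyl ethers, ketal and chromenone are inert.

Step 9
Reactants: 14 5,7-bis(benzyloxy)-2-(7-hydroxy-2,2-diphenyl-1,3-benzodioxol-5-yl)chromen-4-one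
Product: 15 6-[5,7-bis(benzyloxy)-4-oxo-4H-chromen-2-yl]-2,2-diphenyl-1,3-benzodioxol-4-yl hydrogen sulfate
Conditions: SO3·pyridine (5 equiv), pyridine, 50 °C; aq. NaHCO3 work-up
Reagents that add atoms: sulfur trioxide–pyridine complex, [O-]S(=O)(=O)[n+]1ccccc1
Why: O-Sulfation of a phenol with a sulfur trioxide–amine complex; 14 has a single free hydroxyl, so the sulfate can only enter at O3', and the basic medium protects the acid-labile ketal and the new sulfate.

Step 10
Reactants: 15 6-[5,7-bis(benzyloxy)-4-oxo-4H-chromen-2-yl]-2,2-diphenyl-1,3-benzodioxol-4-yl hydrogen sulfate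
Product: 16 tricetin 3'-sulfate, 5-(5,7-dihydroxy-4-oxo-4H-chromen-2-yl)-2,3-dihydroxyphenyl hydrogen sulfate
Conditions: H2 (1 atm), Pd/C (10 wt % Pd), THF–MeOH 1:1, 23 °C
Reagents that add atoms: none
Why: Catalytic hydrogenolysis cleaves the two benzyl ethers and both benzylic C–O bonds of the diphenylmethylene ketal in one neutral operation; an aryl sulfate salt is stable to these conditions, and the conjugated, aromatic-like C2–C3 bond of a flavone is normally retained at atmospheric pressure.

## Compound list

1 | 3,5-bis(benzyloxy)phenol | Oc1cc(OCc2ccccc2)cc(OCc2ccccc2)c1 | starting material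
2 | 3,5-bis(benzyloxy)-2-iodophenol | Oc1cc(OCc2ccccc2)cc(OCc2ccccc2)c1I | intermediate
3 | methyl gallate | COC(=O)c1cc(O)c(O)c(O)c1 | starting material
4 | dichlorodiphenylmethane | ClC(Cl)(c1ccccc1)c1ccccc1 | starting material
5 | methyl 7-hydroxy-2,2-diphenyl-1,3-benzodioxole-5-carboxylate | COC(=O)c1cc(O)c2OC(c3ccccc3)(c3ccccc3)Oc2c1 | intermediate
6 | methyl 2,2-diphenyl-7-(triisopropylsilyloxy)-1,3-benzodioxole-5-carboxylate | COC(=O)c1cc(O[Si](C(C)C)(C(C)C)C(C)C)c2OC(c3ccccc3)(c3ccccc3)Oc2c1 | intermediate
7 | [2,2-diphenyl-7-(triisopropylsilyloxy)-1,3-benzodioxol-5-yl]methanol | OCc1cc(O[Si](C(C)C)(C(C)C)C(C)C)c2OC(c3ccccc3)(c3ccccc3)Oc2c1 | intermediate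
8 | 2,2-diphenyl-7-(triisopropylsilyloxy)-1,3-benzodioxole-5-carbaldehyde | O=Cc1cc(O[Si](C(C)C)(C(C)C)C(C)C)c2OC(c3ccccc3)(c3ccccc3)Oc2c1 | intermediate
9 | 6-ethynyl-2,2-diphenyl-4-(triisopropylsilyloxy)-1,3-benzodioxole | C#Cc1cc(O[Si](C(C)C)(C(C)C)C(C)C)c2OC(c3ccccc3)(c3ccccc3)Oc2c1 | intermediate
10 | carbon monoxide | [C-]#[O+] | starting material
11 | 1-[2,4-bis(benzyloxy)-6-hydroxyphenyl]-3-[2,2-diphenyl-7-(triisopropylsilyloxy)-1,3-benzodioxol-5-yl]prop-2-yn-1-one | O=C(C#Cc1cc(O[Si](C(C)C)(C(C)C)C(C)C)c2OC(c3ccccc3)(c3ccccc3)Oc2c1)c1c(O)cc(OCc2ccccc2)cc1OCc1ccccc1 | intermediate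
12 | (E)-1-[2,4-bis(benzyloxy)-6-hydroxyphenyl]-3-(diethylamino)-3-[2,2-diphenyl-7-(triisopropylsilyloxy)-1,3-benzodioxol-5-yl]prop-2-en-1-one | CCN(CC)/C(=C/C(=O)c1c(O)cc(OCc2ccccc2)cc1OCc1ccccc1)c1cc(O[Si](C(C)C)(C(C)C)C(C)C)c2OC(c3ccccc3)(c3ccccc3)Oc2c1 | intermediate
13 | 5,7-bis(benzyloxy)-2-[2,2-diphenyl-7-(triisopropylsilyloxy)-1,3-benzodioxol-5-yl]chromen-4-one | O=c1cc(-c2cc(O[Si](C(C)C)(C(C)C)C(C)C)c3OC(c4ccccc4)(c4ccccc4)Oc3c2)oc2cc(OCc3ccccc3)cc(OCc3ccccc3)c12 | intermediate
14 | 5,7-bis(benzyloxy)-2-(7-hydroxy-2,2-diphenyl-1,3-benzodioxol-5-yl)chromen-4-one | O=c1cc(-c2cc(O)c3OC(c4ccccc4)(c4ccccc4)Oc3c2)oc2cc(OCc3ccccc3)cc(OCc3ccccc3)c12 | intermediate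
15 | 6-[5,7-bis(benzyloxy)-4-oxo-4H-chromen-2-yl]-2,2-diphenyl-1,3-benzodioxol-4-yl hydrogen sulfate | O=c1cc(-c2cc(OS(=O)(=O)O)c3OC(c4ccccc4)(c4ccccc4)Oc3c2)oc2cc(OCc3ccccc3)cc(OCc3ccccc3)c12 | intermediate
16 | tricetin 3'-sulfate, 5-(5,7-dihydroxy-4-oxo-4H-chromen-2-yl)-2,3-dihydroxyphenyl hydrogen sulfate | O=c1cc(-c2cc(O)c(O)c(OS(=O)(=O)O)c2)oc2cc(O)cc(O)c12 | target

## Step count and risks

Total: 10 steps. Longest linear sequence: 9 steps (steps 2–10, from methyl gallate); step 1 is the one-step side branch to the ring A partner.

**Step 7 (key step).**
- What may go wrong: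
  - Oxidative addition at the iodide, flanked by a hydroxyl and a benzyloxy group, may be slow enough for the catalyst to aggregate to palladium black.
  - Direct alkynylation without CO uptake may compete and lead on to benzofuran formation.
  - The aroylpalladium species may be captured by diethylamine before the alkyne is transferred.
  - The hot amine may loosen the silyl ether before coupling.
- Fallback: this sets out from aldehyde 8 and gives up the three-component union for a two-stage construction. Aldol condensation of 8 with the commercially available ketone 1-[2,4-bis(benzyloxy)-6-hydroxyphenyl]ethanone F1 [LiN(SiMe3)2, THF, −78 → 23 °C] should give the chalcone (E)-1-[2,4-bis(benzyloxy)-6-hydroxyphenyl]-3-[2,2-diphenyl-7-(triisopropylsilyloxy)-1,3-benzodioxol-5-yl]prop-2-en-1-one F2. Oxidative cyclisation of F2 (catalytic I2, DMSO, 130 °C) should close ring C and return to the route at 13. Loss of the silyl group on the way would be harmless, since it would give 14 directly.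

**Step 1.**
- What may go wrong: all three free ring positions are activated by three oxygens, so iodination para to the hydroxyl (between the two benzyloxy groups) and double iodination may erode the yield of the ortho isomer.
- Fallback: this sets out from 1 and replaces electrophilic substitution by directed metalation. Protection (MOMCl, iPr2NEt, CH2Cl2) gives 1,3-bis(benzyloxy)-5-(methoxymethoxy)benzene F3. Lithiation ortho to the chelating acetal (n-BuLi, THF, 0 °C) and quenching with I2 give 1,5-bis(benzyloxy)-2-iodo-3-(methoxymethoxy)benzene F4. Acidic methanolysis (HCl, MeOH, 40 °C) returns to the route at 2.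

**Step 6.**
- What may go wrong: addition of the lithiated diazo reagent to the electron-rich, weakly electrophilic aldehyde may be incomplete, and the alkylidene carbene may be diverted by insertion into the N–H bond of diisopropylamine instead of rearranging.
- Fallback: this sets out from 8 and uses the Corey–Fuchs sequence. CBr4 and PPh3 (CH2Cl2, 0 °C) give 6-(2,2-dibromoethenyl)-2,2-diphenyl-4-(triisopropylsilyloxy)-1,3-benzodioxole F5. Treatment with n-BuLi (THF, −78 °C) and protonation return to the route at 9.

**Step 10.**
- What may go wrong:
  - Cleavage of the diphenylmethylene ketal may be slow.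
  - On prolonged reaction the sulfate may be lost by hydrolysis once the medium drifts acidic.
  - The C2–C3 bond may begin to be saturated.
  - Traces of pyridine or sulfur species carried over from step 9 may inhibit the catalyst.
- Fallback: this sets out from 14 and carries the sulfate as a neutral, chromatographable diester. Reaction of 14 with 2,2,2-trichloroethyl chlorosulfate (NEt3, DMAP, THF) gives 5,7-bis(benzyloxy)-2-{2,2-diphenyl-7-[(2,2,2-trichloroethoxy)sulfonyloxy]-1,3-benzodioxol-5-yl}chromen-4-one F6, which can be purified on silica. Buffered transfer hydrogenolysis (Pd/C, HCO2NH4, MeOH, 23 °C) should strip the trichloroethyl group together with the benzyl ethers and the ketal and return to the route at 16, bypassing 15.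

## Further compounds

F1 | step 7 | 1-[2,4-bis(benzyloxy)-6-hydroxyphenyl]ethanone | CC(=O)c1c(O)cc(OCc2ccccc2)cc1OCc1ccccc1
F2 | step 7 | (E)-1-[2,4-bis(benzyloxy)-6-hydroxyphenyl]-3-[2,2-diphenyl-7-(triisopropylsilyloxy)-1,3-benzodioxol-5-yl]prop-2-en-1-one | O=C(/C=C/c1cc(O[Si](C(C)C)(C(C)C)C(C)C)c2OC(c3ccccc3)(c3ccccc3)Oc2c1)c1c(O)cc(OCc2ccccc2)cc1OCc1ccccc1
F3 | step 1 | 1,3-bis(benzyloxy)-5-(methoxymethoxy)benzene | COCOc1cc(OCc2ccccc2)cc(OCc2ccccc2)c1
F4 | step 1 | 1,5-bis(benzyloxy)-2-iodo-3-(methoxymethoxy)benzene | COCOc1cc(OCc2ccccc2)cc(OCc2ccccc2)c1I
F5 | step 6 | 6-(2,2-dibromoethenyl)-2,2-diphenyl-4-(triisopropylsilyloxy)-1,3-benzodioxole | BrC(Br)=Cc1cc(O[Si](C(C)C)(C(C)C)C(C)C)c2OC(c3ccccc3)(c3ccccc3)Oc2c1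
F6 | step 10 | 5,7-bis(benzyloxy)-2-{2,2-diphenyl-7-[(2,2,2-trichloroethoxy)sulfonyloxy]-1,3-benzodioxol-5-yl}chromen-4-one | O=c1cc(-c2cc(OS(=O)(=O)OCC(Cl)(Cl)Cl)c3OC(c4ccccc4)(c4ccccc4)Oc3c2)oc2cc(OCc3ccccc3)cc(OCc3ccccc3)c12
A1 | alternative 1 | 3-[7-(allyloxy)-2,2-diphenyl-1,3-benzodioxol-5-yl]-1-[2,4-bis(benzyloxy)-6-hydroxyphenyl]prop-2-yn-1-one | O=C(C#Cc1cc(OCC=C)c2OC(c3ccccc3)(c3ccccc3)Oc2c1)c1c(O)cc(OCc2ccccc2)cc1OCc1ccccc1
A2 | alternative 1 | 3,5-bis(benzyloxy)-2-(trimethylsilyl)phenyl trifluoromethanesulfonate | C[Si](C)(C)c1c(OS(=O)(=O)C(F)(F)F)cc(OCc2ccccc2)cc1OCc1ccccc1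
A3 | alternative 1 | 3-[7-(allyloxy)-2,2-diphenyl-1,3-benzodioxol-5-yl]prop-2-ynoic acid | OC(=O)C#Cc1cc(OCC=C)c2OC(c3ccccc3)(c3ccccc3)Oc2c1
A4 | alternative 2 | 2-[7-(allyloxy)-2,2-diphenyl-1,3-benzodioxol-5-yl]-5,7-dihydroxychromen-4-one | O=c1cc(-c2cc(OCC=C)c3OC(c4ccccc4)(c4ccccc4)Oc3c2)oc2cc(O)cc(O)c12
A5 | alternative 2 | methyl 4-{6-[7-(allyloxy)-2,2-diphenyl-1,3-benzodioxol-5-yl]-4-oxo-4H-pyran-2-yl}-3-oxobutanoate | COC(=O)CC(=O)Cc1cc(=O)cc(-c2cc(OCC=C)c3OC(c4ccccc4)(c4ccccc4)Oc3c2)o1
A6 | alternative 3 | 2-[7-(allyloxy)-2,2-diphenyl-1,3-benzodioxol-5-yl]-5,7-bis(benzyloxy)chromen-4-one | C=CCOc1cc(cc2OC(c3ccccc3)(c3ccccc3)Oc12)-c1cc(=O)c2c(OCc3ccccc3)cc(OCc3ccccc3)cc2o1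
A7 | alternative 3 | 1-[7-(allyloxy)-2,2-diphenyl-1,3-benzodioxol-5-yl]-3-[2,4-bis(benzyloxy)-6-bromophenyl]propane-1,3-dione | O=C(CC(=O)c1cc(OCC=C)c2OC(c3ccccc3)(c3ccccc3)Oc2c1)c1c(Br)cc(OCc2ccccc2)cc1OCc1ccccc1
A8 | alternative 3 | 1-[2,4-bis(benzyloxy)-6-bromophenyl]ethanone | CC(=O)c1c(Br)cc(OCc2ccccc2)cc1OCc1ccccc1
A9 | alternative 3 | methyl 7-(allyloxy)-2,2-diphenyl-1,3-benzodioxole-5-carboxylate | COC(=O)c1cc(OCC=C)c2OC(c3ccccc3)(c3ccccc3)Oc2c1
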